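## Retrosynthetic overview

1. Target 32 ⇒ C8 ester disconnection to hydroxy lactone 26 and acid 29 (from (R)-Roche ester 27); both exo-methylene groups are made late (lactone α-methylenation; aldehyde α-methylenation at C4).
2. Lactone 22 ⇒ enone 15: acetate arm on C7 by α-iodination/Negishi coupling, C6–O by conjugate borylation, C8–OH by thermodynamic ketone reduction.
3. Enone 15 ⇒ ketone 9 ⇒ enone 5 by two copper-catalysed conjugate additions (methyl, then vinyl anti to the C5 substituent, giving quaternary C10).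
4. Key fragment union (C5–C6 bond): enamine-catalysed intermolecular Michael addition of aldehyde 2 to methyl vinyl ketone 3, giving 4; the C5 centre set here relays all ring stereocentres.
5. Ring order: cyclohexane first (Michael, then intramolecular aldol condensation, steps 2–3); γ-lactone second (step 16).

Convention: elemane numbering is used for ring positions (C10 = quaternary carbon, then C9, C8, C7, C6, C5 round the ring; C4(=C3)–C15 on C5; C11(=C13)–C12 on C7; C14 = methyl; C1=C2 = vinyl); β is the face of the C10 methyl group in the target, α the opposite face.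

## Route

Step 1
Reactants: 1 methyl 4,4-dimethoxybutanoate
Product: 2 4,4-dimethoxybutanal
Conditions: iBu2AlH (1.05 equiv), CH2Cl2, −78 °C; aq. potassium sodium tartrate
Reagents that add atoms: none
Why: Partial ester reduction at low temperature stops at the aldehyde because the tetrahedral aluminium hemiacetal survives until work-up.

Step 2
Reactants: 2 4,4-dimethoxybutanal; 3 but-3-en-2-one (methyl vinyl ketone)
Product: 4 (S)-2-(2,2-dimethoxyethyl)-5-oxohexanal
Conditions: (S)-2-[methoxy(diphenyl)methyl]pyrrolidine (5 mol%), ethyl 3,4-dihydroxybenzoate (20 mol%), neat, 4 °C, 36 h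
Reagents that add atoms: none
Why: Enamine-catalysed intermolecular Michael addition in which the (E)-enamine is attacked on the face remote from the diphenyl(methoxy)methyl group, which sets C5 as (S).

Step 3
Reactants: 4 (S)-2-(2,2-dimethoxyethyl)-5-oxohexanal
Product: 5 (S)-4-(2,2-dimethoxyethyl)cyclohex-2-en-1-one
Conditions: LiOH (cat.), iPrOH, rt
Reagents that add atoms: none
Why: Intramolecular aldol condensation of the methyl ketone enolate onto the aldehyde can only close the six-membered ring and creates no new stereocentre.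

Step 4
Reactants: 5 (S)-4-(2,2-dimethoxyethyl)cyclohex-2-en-1-one
Product: 7 (S)-4-(2,2-dimethoxyethyl)-3-methylcyclohex-2-en-1-one, via silyl enol ether 6 (not isolated)
Conditions: MeMgBr, CuBr·SMe2 (10 mol%), Me3SiCl, THF, −78 °C; then Pd(OAc)2 (10 mol%), O2 (1 atm), DMSO, rt
Reagents that add atoms: methylmagnesium bromide, C[Mg]Br
Why: Copper-catalysed conjugate addition trapped as the silyl enol ether, followed by Saegusa–Ito dehydrogenation, returns the enone with the methyl group now on C10.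

Step 5
Reactants: 7 (S)-4-(2,2-dimethoxyethyl)-3-methylcyclohex-2-en-1-one
Product: 9 (3S,4S)-3-ethenyl-4-(2,2-dimethoxyethyl)-3-methylcyclohexan-1-one, via silyl enol ether 8 (not isolated)
Conditions: CH2=CHMgBr, CuBr·SMe2 (20 mol%), Me3SiCl, THF, −78 °C; then K2CO3 (cat.), MeOH, 0 °C
Reagents that add atoms: vinylmagnesium bromide, C=C[Mg]Br
Why: In this copper-catalysed conjugate addition the C5 substituent sits pseudoaxial (allylic strain with the C10 methyl) and the vinyl group enters anti to it, fixing the quaternary centre as 10α-vinyl/10β-methyl.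

Step 6
Reactants: 9 (3S,4S)-3-ethenyl-4-(2,2-dimethoxyethyl)-3-methylcyclohexan-1-one
Product: 10 2-[(1S,2S)-2-ethenyl-2-methyl-4-oxocyclohexyl]acetaldehyde
Conditions: 1 M HCl, THF, 0 °C → rt
Reagents that add atoms: water, O
Why: Acid-catalysed acetal hydrolysis unmasks the aldehyde, and neither C5 nor C10 is α to a carbonyl, so nothing can epimerise.

Step 7
Reactants: 10 2-[(1S,2S)-2-ethenyl-2-methyl-4-oxocyclohexyl]acetaldehyde
Product: 11 2-[(1R,2S)-2-ethenyl-2-methyl-4-oxocyclohexyl]prop-2-enal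
Conditions: 37% aq. CH2O, pyrrolidine (10 mol%), propionic acid (10 mol%), iPrOH, 45 °C
Reagents that add atoms: formaldehyde, C=O
Why: Amine-catalysed Mannich condensation and elimination (aldehyde α-methylenation) is selective for the aldehyde over the ring ketone and installs C3.

Step 8
Reactants: 11 2-[(1R,2S)-2-ethenyl-2-methyl-4-oxocyclohexyl]prop-2-enal
Product: 12 (3S,4R)-3-ethenyl-4-(3-hydroxyprop-1-en-2-yl)-3-methylcyclohexan-1-one
Conditions: NaBH(OAc)3 (3 equiv), PhH, 60 °C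
Reagents that add atoms: none
Why: Chemoselective 1,2-reduction, since triacetoxyborohydride reduces aldehydes but leaves ketones untouched.

Step 9
Reactants: 12 (3S,4R)-3-ethenyl-4-(3-hydroxyprop-1-en-2-yl)-3-methylcyclohexan-1-one
Product: 13 (3S,4R)-4-{3-[(tert-butyldiphenylsilyl)oxy]prop-1-en-2-yl}-3-ethenyl-3-methylcyclohexan-1-one
Conditions: tBuPh2SiCl, imidazole, CH2Cl2, rt
Reagents that add atoms: tert-butyl(chloro)diphenylsilane, CC(C)(C)[Si](Cl)(c1ccccc1)c1ccccc1
Why: Standard silylation gives a primary silyl ether robust enough to last to the final step.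

Step 10
Reactants: 13 (3S,4R)-4-{3-[(tert-butyldiphenylsilyl)oxy]prop-1-en-2-yl}-3-ethenyl-3-methylcyclohexan-1-one
Product: 15 (4R,5S)-4-{3-[(tert-butyldiphenylsilyl)oxy]prop-1-en-2-yl}-5-ethenyl-5-methylcyclohex-2-en-1-one, via silyl enol ether 14 (not isolated)
Conditions: LiN(iPr)2 (commercial solution), Me3SiCl, THF, −78 °C; then Pd(OAc)2 (10 mol%), O2, DMSO, rt
Reagents that add atoms: none
Why: Kinetic deprotonation occurs at C7 because C9 is neopentylic, and Saegusa–Ito oxidation of the resulting silyl enol ether gives the C6=C7 enone.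

Step 11
Reactants: 15 (4R,5S)-4-{3-[(tert-butyldiphenylsilyl)oxy]prop-1-en-2-yl}-5-ethenyl-5-methylcyclohex-2-en-1-one
Product: 16 (4R,5S)-4-{3-[(tert-butyldiphenylsilyl)oxy]prop-1-en-2-yl}-5-ethenyl-2-iodo-5-methylcyclohex-2-en-1-one
Conditions: I2, pyridine, CH2Cl2, rt
Reagents that add atoms: iodine, [I][I]
Why: Johnson α-iodination of an enone (pyridine conjugate addition, iodination, elimination) leaves the isolated alkenes alone.

Step 12
Reactants: 16 (4R,5S)-4-{3-[(tert-butyldiphenylsilyl)oxy]prop-1-en-2-yl}-5-ethenyl-2-iodo-5-methylcyclohex-2-en-1-one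
Product: 17 ethyl 2-[(3R,4S)-3-{3-[(tert-butyldiphenylsilyl)oxy]prop-1-en-2-yl}-4-ethenyl-4-methyl-6-oxocyclohex-1-en-1-yl]acetate
Conditions: BrZnCH2CO2Et (2 equiv, commercial solution), Pd2(dba)3 (2.5 mol%), XPhos (10 mol%), THF, 45 °C
Reagents that add atoms: (2-ethoxy-2-oxoethyl)zinc bromide, CCOC(=O)C[Zn]Br
Why: Negishi cross-coupling of the Reformatsky reagent with the vinyl iodide places the acetate arm regiospecifically on C7.

Step 13
Reactants: 17 ethyl 2-[(3R,4S)-3-{3-[(tert-butyldiphenylsilyl)oxy]prop-1-en-2-yl}-4-ethenyl-4-methyl-6-oxocyclohex-1-en-1-yl]acetate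
Product: 18 β-boryl ketone (ketone 13 carrying 7β-CH2CO2Et and 6α-pinacolboryl)
Conditions: CuCl (10 mol%), DPEphos (10 mol%), NaOtBu (15 mol%), B2pin2 (1.2 equiv), MeOH (2 equiv), THF, rt
Reagents that add atoms: bis(pinacolato)diboron, CC1(C)OB(OC1(C)C)B1OC(C)(C)C(C)(C)O1
Why: Copper-catalysed conjugate borylation delivers boron to C6 anti to the adjacent C5 substituent (6α), and C7, being α to the ketone, equilibrates under the alkoxide conditions to the all-equatorial 7β epimer.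

Step 14
Reactants: 18 β-boryl ketone
Product: 19 8α-alcohol (8α-OH, 7β-CH2CO2Et, 6α-pinacolboryl)
Conditions: SmI2 (2.5 equiv), THF/H2O, 0 °C
Reagents that add atoms: none
Why: Single-electron ketone reduction is expected to give the thermodynamically favoured equatorial 8α-alcohol (its epimer is syn-axial to the C10 methyl), whereas hydride reagents attack from the open α face and give mainly the axial alcohol.

Step 15
Reactants: 19 8α-alcohol
Product: 20 8α-triethylsilyl ether of 19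
Conditions: Et3SiOTf, 2,6-lutidine, CH2Cl2, −78 °C
Reagents that add atoms: triethylsilyl trifluoromethanesulfonate, CC[Si](CC)(CC)OS(=O)(=O)C(F)(F)F
Why: Immediate silylation blocks the C8 hydroxyl so that only the C6 oxygen can later close the lactone.

Step 16
Reactants: 20 8α-triethylsilyl ether
Product: 22 trans-fused 6α,12-lactone (8α-OSiEt3; 15-O-silyl), via hydroxy ester 21 (not isolated)
Conditions: H2O2 (30% aq.), NaHCO3, THF/H2O, 0 °C → rt; then PPTS (cat.), PhMe, 60 °C
Reagents that add atoms: hydrogen peroxide, OO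
Why: Oxidation of the C–B bond with retention gives the 6α-alcohol, which is the only free hydroxyl and lactonises onto the neighbouring ester to the trans-fused γ-lactone.

Step 17
Reactants: 22 trans-fused 6α,12-lactone
Product: 25 α-methylene lactone (8α-OSiEt3), via Mannich base 23 (not isolated), via ammonium iodide 24 (not isolated)
Conditions: LiN(SiMe3)2, THF, −78 °C, then CH2=NMe2+ I−; MeI, MeOH, rt; DBU, CH2Cl2, rt
Reagents that add atoms: Eschenmoser's salt (N,N-dimethylmethyleneiminium iodide), C=[N+](C)C.[I-]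
Why: Mannich reaction of the lactone enolate, quaternisation and E1cB elimination give the exo-methylene (C13) without touching the protected C8 oxygen.

Step 18
Reactants: 25 α-methylene lactone (8α-OSiEt3)
Product: 26 8α-hydroxy α-methylene lactone (15-O-tert-butyldiphenylsilyl)
Conditions: HF·pyridine, pyridine, THF, 0 °C
Reagents that add atoms: none
Why: Selective desilylation, because the secondary triethylsilyl ether is cleaved far faster than the primary tert-butyldiphenylsilyl ether.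

Step 19
Reactants: 27 methyl (R)-3-hydroxy-2-methylpropanoate
Product: 28 methyl (R)-3-[(tert-butyldimethylsilyl)oxy]-2-methylpropanoate
Conditions: tBuMe2SiCl, imidazole, CH2Cl2, rt
Reagents that add atoms: tert-butyl(chloro)dimethylsilane, CC(C)(C)[Si](C)(C)Cl
Why: Standard silyl protection of the primary alcohol; the stereocentre comes from the chiral pool.

Step 20
Reactants: 28 methyl (R)-3-[(tert-butyldimethylsilyl)oxy]-2-methylpropanoate
Product: 29 (R)-3-[(tert-butyldimethylsilyl)oxy]-2-methylpropanoic acid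
Conditions: LiOH, THF/MeOH/H2O, 0 °C → rt; then 1 M HCl to pH 3
Reagents that add atoms: lithium hydroxide, [Li+].[OH-]
Why: Ester saponification at low temperature does not epimerise the α-centre.

Step 21
Reactants: 26 8α-hydroxy α-methylene lactone; 29 (R)-3-[(tert-butyldimethylsilyl)oxy]-2-methylpropanoic acid
Product: 31 bis-silyl ether of the target (15-O-tert-butyldiphenylsilyl; side-chain O-tert-butyldimethylsilyl), via mixed anhydride 30 (not isolated)
Conditions: 29, 2,4,6-Cl3C6H2COCl, Et3N, THF, rt; then 26, DMAP (cat.), PhMe, rt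
Reagents that add atoms: none
Why: Yamaguchi esterification acylates the hindered equatorial C8 alcohol with retention at C8 and without epimerising the acid.

Step 22
Reactants: 31 bis-silyl ether of the target
Product: 32 CNP0133858.1 (target)
Conditions: HF·pyridine (excess), pyridine, THF, 0 °C → rt
Reagents that add atoms: none
Why: Global fluoride desilylation under mildly acidic conditions spares the ester, the lactone and both exo-methylene groups.

## Compound list

1 | methyl 4,4-dimethoxybutanoate | COC(=O)CCC(OC)OC | starting material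
2 | 4,4-dimethoxybutanal | O=CCCC(OC)OC | intermediate
3 | but-3-en-2-one (methyl vinyl ketone) | CC(=O)C=C | starting material
4 | (S)-2-(2,2-dimethoxyethyl)-5-oxohexanal | O=C[C@H](CC(OC)OC)CCC(C)=O | intermediate
5 | (S)-4-(2,2-dimethoxyethyl)cyclohex-2-en-1-one | O=C1C=C[C@H](CC(OC)OC)CC1 | intermediate
6 | {[(3S,4S)-4-(2,2-dimethoxyethyl)-3-methylcyclohex-1-en-1-yl]oxy}trimethylsilane (3,4-trans) | C[Si](C)(C)OC1=C[C@@H](C)[C@H](CC(OC)OC)CC1 | intermediate
7 | (S)-4-(2,2-dimethoxyethyl)-3-methylcyclohex-2-en-1-one | O=C1C=C(C)[C@H](CC(OC)OC)CC1 | intermediate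
8 | {[(3S,4S)-3-ethenyl-4-(2,2-dimethoxyethyl)-3-methylcyclohex-1-en-1-yl]oxy}trimethylsilane | C=C[C@]1(C)C=C(O[Si](C)(C)C)CC[C@H]1CC(OC)OC | intermediate
9 | (3S,4S)-3-ethenyl-4-(2,2-dimethoxyethyl)-3-methylcyclohexan-1-one (vinyl trans to the side chain) | C=C[C@]1(C)CC(=O)CC[C@H]1CC(OC)OC | intermediate
10 | 2-[(1S,2S)-2-ethenyl-2-methyl-4-oxocyclohexyl]acetaldehyde | C=C[C@]1(C)CC(=O)CC[C@H]1CC=O | intermediate
11 | 2-[(1R,2S)-2-ethenyl-2-methyl-4-oxocyclohexyl]prop-2-enal | C=C[C@]1(C)CC(=O)CC[C@H]1C(=C)C=O | intermediate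
12 | (3S,4R)-3-ethenyl-4-(3-hydroxyprop-1-en-2-yl)-3-methylcyclohexan-1-one | C=C[C@]1(C)CC(=O)CC[C@H]1C(=C)CO | intermediate
13 | (3S,4R)-4-{3-[(tert-butyldiphenylsilyl)oxy]prop-1-en-2-yl}-3-ethenyl-3-methylcyclohexan-1-one | C=C[C@]1(C)CC(=O)CC[C@H]1C(=C)CO[Si](c1ccccc1)(c1ccccc1)C(C)(C)C | intermediate
14 | kinetic trimethylsilyl enol ether of 13 (C7=C8–OSiMe3) | C=C[C@]1(C)CC(O[Si](C)(C)C)=CC[C@H]1C(=C)CO[Si](c1ccccc1)(c1ccccc1)C(C)(C)C | intermediate
15 | (4R,5S)-4-{3-[(tert-butyldiphenylsilyl)oxy]prop-1-en-2-yl}-5-ethenyl-5-methylcyclohex-2-en-1-one | C=C[C@]1(C)CC(=O)C=C[C@H]1C(=C)CO[Si](c1ccccc1)(c1ccccc1)C(C)(C)C | intermediate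
16 | (4R,5S)-4-{3-[(tert-butyldiphenylsilyl)oxy]prop-1-en-2-yl}-5-ethenyl-2-iodo-5-methylcyclohex-2-en-1-one | C=C[C@]1(C)CC(=O)C(I)=C[C@H]1C(=C)CO[Si](c1ccccc1)(c1ccccc1)C(C)(C)C | intermediate
17 | ethyl 2-[(3R,4S)-3-{3-[(tert-butyldiphenylsilyl)oxy]prop-1-en-2-yl}-4-ethenyl-4-methyl-6-oxocyclohex-1-en-1-yl]acetate | C=C[C@]1(C)CC(=O)C(CC(=O)OCC)=C[C@H]1C(=C)CO[Si](c1ccccc1)(c1ccccc1)C(C)(C)C | intermediate
18 | β-boryl ketone: ketone 13 carrying 7β-CH2CO2Et and 6α-(4,4,5,5-tetramethyl-1,3,2-dioxaborolan-2-yl) | C=C[C@]1(C)CC(=O)[C@@H](CC(=O)OCC)[C@H](B2OC(C)(C)C(C)(C)O2)[C@H]1C(=C)CO[Si](c1ccccc1)(c1ccccc1)C(C)(C)C | intermediate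
19 | 8α-alcohol of 18 (8α-OH, 7β-CH2CO2Et, 6α-pinacolboryl) | C=C[C@]1(C)C[C@H](O)[C@@H](CC(=O)OCC)[C@H](B2OC(C)(C)C(C)(C)O2)[C@H]1C(=C)CO[Si](c1ccccc1)(c1ccccc1)C(C)(C)C | intermediate
20 | 8α-triethylsilyl ether of 19 | C=C[C@]1(C)C[C@H](O[Si](CC)(CC)CC)[C@@H](CC(=O)OCC)[C@H](B2OC(C)(C)C(C)(C)O2)[C@H]1C(=C)CO[Si](c1ccccc1)(c1ccccc1)C(C)(C)C | intermediate
21 | 6α-hydroxy ester (6α-OH, 7β-CH2CO2Et, 8α-OSiEt3) | C=C[C@]1(C)C[C@H](O[Si](CC)(CC)CC)[C@@H](CC(=O)OCC)[C@H](O)[C@H]1C(=C)CO[Si](c1ccccc1)(c1ccccc1)C(C)(C)C | intermediate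
22 | trans-fused 6α,12-lactone with 8α-OSiEt3 and 15-O-tert-butyldiphenylsilyl | C=C[C@]1(C)C[C@H](O[Si](CC)(CC)CC)[C@H]2CC(=O)O[C@@H]2[C@H]1C(=C)CO[Si](c1ccccc1)(c1ccccc1)C(C)(C)C | intermediate
23 | Mannich base of 22 (11-dimethylaminomethyl lactone; C11 epimers) | C=C[C@]1(C)C[C@H](O[Si](CC)(CC)CC)[C@H]2C(CN(C)C)C(=O)O[C@@H]2[C@H]1C(=C)CO[Si](c1ccccc1)(c1ccccc1)C(C)(C)C | intermediate
24 | trimethylammoniomethyl lactone iodide from 23 | C=C[C@]1(C)C[C@H](O[Si](CC)(CC)CC)[C@H]2C(C[N+](C)(C)C)C(=O)O[C@@H]2[C@H]1C(=C)CO[Si](c1ccccc1)(c1ccccc1)C(C)(C)C.[I-] | intermediate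
25 | α-methylene lactone with 8α-OSiEt3 and 15-O-tert-butyldiphenylsilyl | C=C[C@]1(C)C[C@H](O[Si](CC)(CC)CC)[C@H]2C(=C)C(=O)O[C@@H]2[C@H]1C(=C)CO[Si](c1ccccc1)(c1ccccc1)C(C)(C)C | intermediate
26 | 8α-hydroxy α-methylene lactone, 15-O-tert-butyldiphenylsilyl | C=C[C@]1(C)C[C@H](O)[C@H]2C(=C)C(=O)O[C@@H]2[C@H]1C(=C)CO[Si](c1ccccc1)(c1ccccc1)C(C)(C)C | intermediate
27 | methyl (R)-3-hydroxy-2-methylpropanoate | COC(=O)[C@H](C)CO | starting material
28 | methyl (R)-3-[(tert-butyldimethylsilyl)oxy]-2-methylpropanoate | COC(=O)[C@H](C)CO[Si](C)(C)C(C)(C)C | intermediate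
29 | (R)-3-[(tert-butyldimethylsilyl)oxy]-2-methylpropanoic acid | OC(=O)[C@H](C)CO[Si](C)(C)C(C)(C)C | intermediate
30 | mixed anhydride of 29 with 2,4,6-trichlorobenzoic acid | O=C(OC(=O)[C@H](C)CO[Si](C)(C)C(C)(C)C)c1c(Cl)cc(Cl)cc1Cl | intermediate
31 | bis-silyl ether of the target (15-O-tert-butyldiphenylsilyl; side-chain O-tert-butyldimethylsilyl) | C=C[C@]1(C)C[C@H](OC(=O)[C@H](C)CO[Si](C)(C)C(C)(C)C)[C@H]2C(=C)C(=O)O[C@@H]2[C@H]1C(=C)CO[Si](c1ccccc1)(c1ccccc1)C(C)(C)C | intermediate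
32 | CNP0133858.1 | C=C[C@]1(C)C[C@H](OC(=O)[C@H](C)CO)[C@H]2C(=C)C(=O)O[C@@H]2[C@H]1C(=C)CO | target

## Step count and risks

Total step count: 22 (20 in the main line, 2 for acid 29). Longest linear sequence: 20 steps (steps 1–18, 21, 22).

The three steps most likely to fail are steps 12, 13 and 14.

**Step 12 (Negishi coupling of the Reformatsky reagent with iodoenone 16).** The coupling may stall through protodeiodination or conjugate addition of the zinc enolate.

**Step 13 (conjugate borylation of the hindered, α-substituted enone 17).** If borylation is slow or unselective, oxygen is delivered to C6 by nucleophilic epoxidation instead; the fallback sets out from 17. tBuOOH/DBU (THF, 0 °C) gives the 6α,7α-epoxy ketone F1, with the peroxide entering anti to the C5 substituent. SmI2 (THF/MeOH, −78 °C) cleaves the Cα–O bond to the β-hydroxy ketone F2, in which C7 equilibrates to 7β. F2 is silylated (Me3SiCl, imidazole) to the trimethylsilyl ether F3, reduced with SmI2/H2O as in step 14 to the 8α-alcohol F4, and protected (Et3SiOTf, 2,6-lutidine) as the bis-silyl ether F5. K2CO3/MeOH removes only the trimethylsilyl group and returns hydroxy ester 21, which lactonises to 22 as in step 16.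

**Step 14 (stereochemistry of the C8 ketone reduction).** If SmI2 gives too much of the axial 8β-alcohol, C8 is set by inversion instead; the fallback sets out from 18. Oxidation (H2O2, NaHCO3) by way of hydroxy ketone F2 and lactonisation (PPTS, PhMe) give the keto lactone F6, which must be kept away from base. LiBH(s-Bu)3 (THF, −78 °C, acetic acid quench) attacks from the open α face and gives the axial 8β-alcohol F7. Mitsunobu reaction (4-nitrobenzoic acid, PPh3, DIAD) inverts C8 to the 8α-(4-nitrobenzoate) F8. Methanolysis (NaN3, MeOH, 40 °C) gives the 8α-alcohol F9, and Et3SiOTf/2,6-lutidine converts F9 into 22, where the fallback rejoins the route.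

## Further compounds

F1 | step 13 | 6α,7α-epoxy ketone from 17 | C=C[C@]1(C)CC(=O)[C@]2(CC(=O)OCC)O[C@@H]2[C@H]1C(=C)CO[Si](c1ccccc1)(c1ccccc1)C(C)(C)C
F2 | step 13 | β-hydroxy ketone (6α-OH, 7β-CH2CO2Et, 8-oxo) | C=C[C@]1(C)CC(=O)[C@@H](CC(=O)OCC)[C@H](O)[C@H]1C(=C)CO[Si](c1ccccc1)(c1ccccc1)C(C)(C)C
F3 | step 13 | 6α-trimethylsilyl ether of F2 | C=C[C@]1(C)CC(=O)[C@@H](CC(=O)OCC)[C@H](O[Si](C)(C)C)[C@H]1C(=C)CO[Si](c1ccccc1)(c1ccccc1)C(C)(C)C
F4 | step 13 | 8α-alcohol of F3 | C=C[C@]1(C)C[C@H](O)[C@@H](CC(=O)OCC)[C@H](O[Si](C)(C)C)[C@H]1C(=C)CO[Si](c1ccccc1)(c1ccccc1)C(C)(C)C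
F5 | step 13 | 8α-triethylsilyl ether of F4 | C=C[C@]1(C)C[C@H](O[Si](CC)(CC)CC)[C@@H](CC(=O)OCC)[C@H](O[Si](C)(C)C)[C@H]1C(=C)CO[Si](c1ccccc1)(c1ccccc1)C(C)(C)C
F6 | step 14 | 8-oxo trans-fused 6α,12-lactone | C=C[C@]1(C)CC(=O)[C@H]2CC(=O)O[C@@H]2[C@H]1C(=C)CO[Si](c1ccccc1)(c1ccccc1)C(C)(C)C
F7 | step 14 | 8β-hydroxy 6α,12-lactone | C=C[C@]1(C)C[C@@H](O)[C@H]2CC(=O)O[C@@H]2[C@H]1C(=C)CO[Si](c1ccccc1)(c1ccccc1)C(C)(C)C
F8 | step 14 | 8α-(4-nitrobenzoyloxy) 6α,12-lactone | C=C[C@]1(C)C[C@H](OC(=O)c2ccc(cc2)[N+](=O)[O-])[C@H]2CC(=O)O[C@@H]2[C@H]1C(=C)CO[Si](c1ccccc1)(c1ccccc1)C(C)(C)C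
F9 | step 14 | 8α-hydroxy 6α,12-lactone | C=C[C@]1(C)C[C@H](O)[C@H]2CC(=O)O[C@@H]2[C@H]1C(=C)CO[Si](c1ccccc1)(c1ccccc1)C(C)(C)C
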